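All runs stem from a simulated flask for an exercise, noise included.

If Q is frozen at its charge, the loss of G becomes pseudo-first-order, with a time constant τ that varies inversely with the Q charged.

in all of them: G 0.17 M
- south-east: Q 1.2 equiv; J 0.051 M; temperature 25 °C; run made earlier
- delta: Q 2.50 equiv; J 0.0510 M; temperature 25 °C; time 6.0 d
- alpha: Q 2.50 equiv; J 0.0510 M; temperature 50 °C; time 6.0 d
- zeta: Q 2.50 equiv; J 0.0510 M; at 50 °C until 40 h, from then on at 0 °C; time 6.0 d
- epsilon: Q 2.50 equiv; J 0.0510 M; temperature 0 °C; time 6.0 d

south-east run (percent of the G charged): time / h: E / % = 1.00: 1; 2.00: 3; 4.00: 3; 8.00: 9; 15.0: 16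

(scatter of a reading: 1.5 percentage points)

- the flask with the highest amount of E, in percent of the G charged ("all alike" if they lie within 1.5 percentage points) (delta / alpha / zeta / epsilon / all alike)
- final E, as a percentage of the G charged, in delta
- final E, as a percentage of the G charged, in alpha
- final E, as a percentage of the G charged, in zeta
- final E, as a percentage of the G charged, in epsilon

- the earlier runs do not show what temperature does; that part of a forecast is a guess

The last south-east reading, 16 % of E at 15.0 h, taken as G lost, gives a time constant of 86.0 h at 1.2 equiv of Q. Scaling by the Q charged gives 41.3 h for delta. This τ, the time constant of G at the delta charge and 25 °C, is a reading and carries the scatter of 1.5 percentage points.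

In slow motion, the reckoning starts delta with G and Q at their full charges and has E climb almost in a straight line while the time is short against τ. J is also charged, at 0.0510 M, and the reckoning gives it no part. By the middle of the run, at half of 6.0 d, the reckoning leaves 17.5 % of the G. At the end the reckoned run has lasted 3.49 time constants and leaves 3.06 % of the G, so the question by then is where the lost G stands. If all of it is E, the reckoning puts delta at 96.9 %. Temperature is outside the readings, so the rest is a guess: a shorter τ in alpha and in the first 40 h of zeta, and a longer one in epsilon.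

The forecast names zeta as highest, with 88 % in delta, 85 % in alpha, 89 % in zeta and 30 % in epsilon, reasoning for zeta that “cooling preserves the product or shifts the equilibrium favourably”, and its delta stands below the figure reckoned here.

The flasks give 54.9 % in delta, 26.9 % in alpha, 60.7 % in zeta and 18.9 % in epsilon, so zeta is highest.

    Q + J → L (k = 0.0120 M⁻¹ min⁻¹, Ea = 60.0 kJ mol⁻¹)
    X ⇌ E + Z (K = 0.160 M, k = 0.0130 min⁻¹, Ea = 91.0 kJ mol⁻¹, ΔH = −50.0 kJ mol⁻¹)
    2 G → D (k = 1.00 × 10⁻⁵ M⁻¹ min⁻¹, Ea = 75.0 kJ mol⁻¹)
    G + Q ⇌ X (K = 13.0 M⁻¹, k = 0.00150 M⁻¹ min⁻¹, Ea = 76.0 kJ mol⁻¹, ΔH = −36.0 kJ mol⁻¹)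
    (constants at 25 °C)

Delta holds 21.0 % of its G at 3.00 d, against the 17.5 % reckoned, and 12.7 % at 6.00 d, against 3.06 %, with 54.9 % as E and 32.0 % as X. For the neighbour of zeta, with 1.00 equiv of Q on the same temperature programme, the reckoning stretches τ from 41.3 h to 103 h on the 25 °C scale, a factor of 2.50. With Q frozen at its charge, the logarithm of the fraction of G left should shrink by that factor. That neighbour ends with 32.9 % of E and 60.2 % of G, against 29.3 % of G in zeta, and the logarithm for zeta stands to that for the neighbour at 2.42.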